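Ring A (C4a, C5, C6, C7, C8, C8a) bears six different substituents and three oxygens, and only the oxygen on C8a, beside the C8 methyl group, may become O1 of ring C. The plan therefore makes ring A from an open chain in one pericyclic operation: irradiation converts an (R)-configured diazo enedione, ArCH(OTES)CH2C(O)CH=C(OMOM)C(O)C(N2)CH2CH=CMe2 with a Z enol ether, into a vinylketene that is intercepted by 1-(triisopropylsiloxy)propyne, and a [2+2]/4π/6π cascade delivers the hexasubstituted phenol with O8a free, O7 silylated and O5 as its MOM ether. The chain comes from an amine-catalysed acetone aldol and an oxalic bis(N-methoxy-N-methylamide); Mitsunobu inversion then closes ring C.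

Key step: step 9

Remark on the chemistry: flavanone numbering (C2 to C8a) is used for the chain carbons throughout; 9 and 12 are drawn as their chelated Z enols; stannane 2, oxamide 7 and 1-propynyllithium 17 are assumed to be purchasable.

Step 1
Reactants: 1 3-bromo-4-methoxybenzaldehyde; 2 tributyl(3-methylbut-2-en-1-yl)stannane
Product: 3 4-methoxy-3-(3-methylbut-2-en-1-yl)benzaldehyde
Conditions: Pd(PPh3)4 (5 mol %), DMF, 100 °C
Reagents that add atoms: none
Why: Stille coupling of an aryl bromide with an allylic stannane should give the linear prenyl arene, and the aldehyde is inert to zerovalent palladium and to the tin reagent.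

Step 2
Reactants: 3 4-methoxy-3-(3-methylbut-2-en-1-yl)benzaldehyde; 4 acetone
Product: 5 (4R)-4-hydroxy-4-[4-methoxy-3-(3-methylbut-2-en-1-yl)phenyl]butan-2-one
Conditions: (S)-N-[(S)-1-hydroxy-4-methyl-1,1-diphenylpentan-2-yl]pyrrolidine-2-carboxamide (10 mol %), acetone, −25 °C
Reagents that add atoms: none
Why: Enamine-catalysed direct aldol addition, in which the L-proline amide holds the aldehyde by its N–H and O–H groups so that the acetone enamine attacks the Re face and C2 should be set as R (a long reaction time is expected for this electron-rich aldehyde).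

Step 3
Reactants: 5 (4R)-4-hydroxy-4-[4-methoxy-3-(3-methylbut-2-en-1-yl)phenyl]butan-2-one
Product: 6 (4R)-4-[4-methoxy-3-(3-methylbut-2-en-1-yl)phenyl]-4-(triethylsilyloxy)butan-2-one
Conditions: Et3SiCl, imidazole, DMF, 0 → 20 °C
Reagents that add atoms: chlorotriethylsilane, CC[Si](Cl)(CC)CC
Why: Silyl ether formation on the secondary alcohol blocks retro-aldol cleavage in the enolate steps and later keeps the hydroxyl from trapping the ketene.

Step 4
Reactants: 6 (4R)-4-[4-methoxy-3-(3-methylbut-2-en-1-yl)phenyl]-4-(triethylsilyloxy)butan-2-one; 7 N,N'-dimethoxy-N,N'-dimethyloxamide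
Product: 9 (2Z,6R)-2-hydroxy-N-methoxy-6-[4-methoxy-3-(3-methylbut-2-en-1-yl)phenyl]-N-methyl-4-oxo-6-(triethylsilyloxy)hex-2-enamide, via lithium enolate 8 (not isolated)
Conditions: LiN(SiMe3)2, THF, −78 °C; then 7 (3 equiv), −78 → 0 °C; aq NH4Cl
Reagents that add atoms: none
Why: Crossed Claisen-type condensation, in which the kinetic methyl enolate acylates one N-methoxy-N-methyl amide carbonyl and the chelated tetrahedral adduct should persist until work-up, so a second addition is prevented.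

Step 5
Reactants: 9 (2Z,6R)-2-hydroxy-N-methoxy-6-[4-methoxy-3-(3-methylbut-2-en-1-yl)phenyl]-N-methyl-4-oxo-6-(triethylsilyloxy)hex-2-enamide; 10 5-bromo-2-methylpent-2-ene
Product: 12 (1R,4Z)-5-hydroxy-1-[4-methoxy-3-(3-methylbut-2-en-1-yl)phenyl]-10-methyl-1-(triethylsilyloxy)undeca-4,9-diene-3,6-dione, via Grignard reagent 11 (not isolated)
Conditions: 10, Mg, THF, 20 °C; then 9, −20 → 20 °C (3.5 equiv of 11); aq NH4Cl
Reagents that add atoms: none
Why: Grignard addition to an N-methoxy-N-methyl amide, in which the first equivalent turns the enol into a magnesium enolate that shields C4 and C5 and the chelated adduct at C8a should release the ketone only on work-up.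

Step 6
Reactants: 12 (1R,4Z)-5-hydroxy-1-[4-methoxy-3-(3-methylbut-2-en-1-yl)phenyl]-10-methyl-1-(triethylsilyloxy)undeca-4,9-diene-3,6-dione
Product: 13 (1R,4Z)-5-(methoxymethoxy)-1-[4-methoxy-3-(3-methylbut-2-en-1-yl)phenyl]-10-methyl-1-(triethylsilyloxy)undeca-4,9-diene-3,6-dione
Conditions: NaH, THF, 0 °C; then MeOCH2Cl, 0 °C
Reagents that add atoms: chloromethyl methyl ether, COCCl
Why: O-alkylation of a chelated sodium 1,3-diketonate, where the charge should sit on the oxygen of the more electrophilic carbonyl (C5, flanked by the C8a carbonyl), as in β-keto esters and hydroxymethylene ketones, and the U-shaped chelate should pass on the Z geometry.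

Step 7
Reactants: 13 (1R,4Z)-5-(methoxymethoxy)-1-[4-methoxy-3-(3-methylbut-2-en-1-yl)phenyl]-10-methyl-1-(triethylsilyloxy)undeca-4,9-diene-3,6-dione
Product: 16 (1R,4Z)-7-diazo-5-(methoxymethoxy)-1-[4-methoxy-3-(3-methylbut-2-en-1-yl)phenyl]-10-methyl-1-(triethylsilyloxy)undeca-4,9-diene-3,6-dione, via lithium dienolate 14 (not isolated), via trifluoroacetyl ketone 15 (not isolated)
Conditions: LiN(SiMe3)2, THF, −78 °C; CF3CO2CH2CF3; then MsN3, Et3N, H2O, MeCN, 20 °C
Reagents that add atoms: methanesulfonyl azide, CS(=O)(=O)N=[N+]=[N-] (the two terminal nitrogens); 2,2,2-trifluoroethyl trifluoroacetate, O=C(OCC(F)(F)F)C(F)(F)F (trifluoroacetyl group, present only in 15)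
Why: Detrifluoroacetylative diazo transfer, in which the C8a ketone, the only carbonyl not deactivated as a vinylogous ester, should be enolised toward C6, and the trifluoroacetyl group activates C6 for diazo transfer and then leaves as the N-sulfonyl amide.

Step 8
Reactants: 17 1-propynyllithium
Product: 19 1-(triisopropylsiloxy)prop-1-yne, via lithium ynolate 18 (not isolated)
Conditions: t-BuOOH, LiN(SiMe3)2, THF, −78 → 0 °C; then iPr3SiOTf, −78 → 0 °C
Reagents that add atoms: tert-butyl hydroperoxide, CC(C)(C)OO; triisopropylsilyl trifluoromethanesulfonate, CC(C)[Si](OS(=O)(=O)C(F)(F)F)(C(C)C)C(C)C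
Why: Electrophilic oxidation of a lithium acetylide by lithium tert-butyl peroxide gives the ynolate, and O-silylation with the bulky silyl triflate should give the isolable siloxyalkyne.

Step 9
Reactants: 16 (1R,4Z)-7-diazo-5-(methoxymethoxy)-1-[4-methoxy-3-(3-methylbut-2-en-1-yl)phenyl]-10-methyl-1-(triethylsilyloxy)undeca-4,9-diene-3,6-dione; 19 1-(triisopropylsiloxy)prop-1-yne
Product: 23 (3R)-1-[2-hydroxy-6-(methoxymethoxy)-3-methyl-5-(3-methylbut-2-en-1-yl)-4-(triisopropylsilyloxy)phenyl]-3-[4-methoxy-3-(3-methylbut-2-en-1-yl)phenyl]-3-(triethylsilyloxy)propan-1-one, via vinylketene 20 (not isolated), via vinylcyclobutenone 21 (not isolated), via dienylketene 22 (not isolated)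
Conditions: 19 (3 equiv), hν (450 nm), ClCH2CH2Cl, 20 °C; then 80 °C
Reagents that add atoms: none
Why: Excitation of the diazo ketone expels N2 and the alkenyl carbon C5 shifts from C8a to C6 (Wolff rearrangement) to give vinylketene 20; the methyl-bearing, nucleophilic carbon of 19 then bonds to the ketene carbon C8a and its siloxy carbon to C6 ([2+2]), cyclobutenone 21 opens (4π) to dienylketene 22, and 6π electrocyclisation between C8a and C4a with enolisation ends at the phenol. The closest known reaction is the Danheiser benzannulation in its photochemical Wolff variant, which turns unsaturated α-diazo ketones and siloxyalkynes into resorcinol monosilyl ethers. Ring A closes by a thermal six-electron electrocyclisation of the dienylketene (C8a–C4a bond), after the C8–C8a and C6–C7 bonds have been made in the [2+2] event. No stereocentre is created, and C2 lies three atoms from the nearest reacting carbon, so its R configuration should pass through unchanged. Two selectivities are needed: the orientation of the alkyne, which the polarised ynol ether supplies, and the suppression of oxa-6π closure of 20 to a 2-pyranone, which the Z enol ether secures by holding the C4 carbonyl trans to the ketene; light of 450 nm is used so that the diazo chromophore is excited selectively and this geometry is not scrambled. The phenol hydroxyl is formed at C8a only, beside the C8 methyl group, while O7 arrives silylated and O5 stays protected, which is the differentiation ring C needs.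

Step 10
Reactants: 23 (3R)-1-[2-hydroxy-6-(methoxymethoxy)-3-methyl-5-(3-methylbut-2-en-1-yl)-4-(triisopropylsilyloxy)phenyl]-3-[4-methoxy-3-(3-methylbut-2-en-1-yl)phenyl]-3-(triethylsilyloxy)propan-1-one
Product: 24 (3R)-3-hydroxy-1-[2-hydroxy-6-(methoxymethoxy)-3-methyl-5-(3-methylbut-2-en-1-yl)-4-(triisopropylsilyloxy)phenyl]-3-[4-methoxy-3-(3-methylbut-2-en-1-yl)phenyl]propan-1-one
Conditions: HF·pyridine, pyridine, THF, 0 °C
Reagents that add atoms: none
Why: Buffered fluoride desilylation should remove the secondary triethylsilyl ether while the hindered aryl triisopropylsilyl ether and the MOM ether stay, and the near-neutral medium avoids ionising the p-methoxybenzylic alcohol.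

Step 11
Reactants: 24 (3R)-3-hydroxy-1-[2-hydroxy-6-(methoxymethoxy)-3-methyl-5-(3-methylbut-2-en-1-yl)-4-(triisopropylsilyloxy)phenyl]-3-[4-methoxy-3-(3-methylbut-2-en-1-yl)phenyl]propan-1-one
Product: 25 (2S)-5-(methoxymethoxy)-2-[4-methoxy-3-(3-methylbut-2-en-1-yl)phenyl]-8-methyl-6-(3-methylbut-2-en-1-yl)-7-(triisopropylsilyloxy)-2,3-dihydro-4H-chromen-4-one
Conditions: PPh3, DIAD, THF (0.01 M), 0 → 20 °C
Reagents that add atoms: none
Why: Intramolecular Mitsunobu etherification, in which the C8a hydroxyl, the only free phenol, displaces the activated C2 oxygen in an SN2 6-exo closure, so ring C should form with inversion from R to S.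

Step 12
Reactants: 25 (2S)-5-(methoxymethoxy)-2-[4-methoxy-3-(3-methylbut-2-en-1-yl)phenyl]-8-methyl-6-(3-methylbut-2-en-1-yl)-7-(triisopropylsilyloxy)-2,3-dihydro-4H-chromen-4-one
Product: 27 (2S)-5,7-dihydroxy-2-[4-methoxy-3-(3-methylbut-2-en-1-yl)phenyl]-8-methyl-6-(3-methylbut-2-en-1-yl)-2,3-dihydro-4H-chromen-4-one, via phenol 26 (not isolated)
Conditions: Bu4NF, AcOH, THF, 0 °C; then HCl (3 M aq), MeOH, 40 °C
Reagents that add atoms: none
Why: Buffered fluoride desilylation of the aryl silyl ether followed by acid methanolysis of the MOM acetal (made labile by the neighbouring C4 carbonyl) should free both phenols without base, so the C2 centre and the prenyl groups are spared.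

Compound list
1 | 3-bromo-4-methoxybenzaldehyde | COc1ccc(C=O)cc1Br | starting material
2 | tributyl(3-methylbut-2-en-1-yl)stannane | CCCC[Sn](CCCC)(CCCC)CC=C(C)C | starting material
3 | 4-methoxy-3-(3-methylbut-2-en-1-yl)benzaldehyde | COc1ccc(C=O)cc1CC=C(C)C | intermediate
4 | acetone | CC(C)=O | starting material
5 | (4R)-4-hydroxy-4-[4-methoxy-3-(3-methylbut-2-en-1-yl)phenyl]butan-2-one | COc1ccc(cc1CC=C(C)C)[C@H](O)CC(C)=O | intermediate
6 | (4R)-4-[4-methoxy-3-(3-methylbut-2-en-1-yl)phenyl]-4-(triethylsilyloxy)butan-2-one | COc1ccc(cc1CC=C(C)C)[C@H](O[Si](CC)(CC)CC)CC(C)=O | intermediate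
7 | N,N'-dimethoxy-N,N'-dimethyloxamide | CON(C)C(=O)C(=O)N(C)OC | starting material
8 | lithium (4R)-4-[4-methoxy-3-(3-methylbut-2-en-1-yl)phenyl]-4-(triethylsilyloxy)but-1-en-2-olate | COc1ccc(cc1CC=C(C)C)[C@H](O[Si](CC)(CC)CC)CC(=C)O[Li] | intermediate (not isolated)
9 | (2Z,6R)-2-hydroxy-N-methoxy-6-[4-methoxy-3-(3-methylbut-2-en-1-yl)phenyl]-N-methyl-4-oxo-6-(triethylsilyloxy)hex-2-enamide | COc1ccc(cc1CC=C(C)C)[C@H](O[Si](CC)(CC)CC)CC(=O)/C=C(\O)C(=O)N(C)OC | intermediate
10 | 5-bromo-2-methylpent-2-ene | CC(C)=CCCBr | starting material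
11 | (4-methylpent-3-en-1-yl)magnesium bromide | CC(C)=CCC[Mg]Br | intermediate (not isolated)
12 | (1R,4Z)-5-hydroxy-1-[4-methoxy-3-(3-methylbut-2-en-1-yl)phenyl]-10-methyl-1-(triethylsilyloxy)undeca-4,9-diene-3,6-dione | COc1ccc(cc1CC=C(C)C)[C@H](O[Si](CC)(CC)CC)CC(=O)/C=C(\O)C(=O)CCC=C(C)C | intermediate
13 | (1R,4Z)-5-(methoxymethoxy)-1-[4-methoxy-3-(3-methylbut-2-en-1-yl)phenyl]-10-methyl-1-(triethylsilyloxy)undeca-4,9-diene-3,6-dione | COc1ccc(cc1CC=C(C)C)[C@H](O[Si](CC)(CC)CC)CC(=O)/C=C(\OCOC)C(=O)CCC=C(C)C | intermediate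
14 | lithium dienolate of 13 (enolate across C8a and C6, geometry not defined) | COc1ccc(cc1CC=C(C)C)[C@H](O[Si](CC)(CC)CC)CC(=O)/C=C(\OCOC)C(O[Li])=CCC=C(C)C | intermediate (not isolated)
15 | (1R,4Z)-5-(methoxymethoxy)-1-[4-methoxy-3-(3-methylbut-2-en-1-yl)phenyl]-10-methyl-1-(triethylsilyloxy)-7-(trifluoroacetyl)undeca-4,9-diene-3,6-dione (both C7 epimers, enolised) | COc1ccc(cc1CC=C(C)C)[C@H](O[Si](CC)(CC)CC)CC(=O)/C=C(\OCOC)C(=O)C(CC=C(C)C)C(=O)C(F)(F)F | intermediate (not isolated)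
16 | (1R,4Z)-7-diazo-5-(methoxymethoxy)-1-[4-methoxy-3-(3-methylbut-2-en-1-yl)phenyl]-10-methyl-1-(triethylsilyloxy)undeca-4,9-diene-3,6-dione | COc1ccc(cc1CC=C(C)C)[C@H](O[Si](CC)(CC)CC)CC(=O)/C=C(\OCOC)C(=O)C(=[N+]=[N-])CC=C(C)C | intermediate (key-step precursor)
17 | 1-propynyllithium | [Li]C#CC | starting material
18 | lithium prop-1-yn-1-olate | CC#CO[Li] | intermediate (not isolated)
19 | 1-(triisopropylsiloxy)prop-1-yne | CC#CO[Si](C(C)C)(C(C)C)C(C)C | intermediate
20 | (3Z,7R)-3-(methoxymethoxy)-7-[4-methoxy-3-(3-methylbut-2-en-1-yl)phenyl]-2-(3-methylbut-2-en-1-yl)-7-(triethylsilyloxy)hepta-1,3-diene-1,5-dione (vinylketene) | COc1ccc(cc1CC=C(C)C)[C@H](O[Si](CC)(CC)CC)CC(=O)/C=C(\OCOC)C(CC=C(C)C)=C=O | intermediate (not isolated)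
21 | 4-[(1Z,5R)-1-(methoxymethoxy)-5-[4-methoxy-3-(3-methylbut-2-en-1-yl)phenyl]-3-oxo-5-(triethylsilyloxy)pent-1-en-1-yl]-2-methyl-4-(3-methylbut-2-en-1-yl)-3-(triisopropylsilyloxy)cyclobut-2-en-1-one (both C4 epimers) | COc1ccc(cc1CC=C(C)C)[C@H](O[Si](CC)(CC)CC)CC(=O)/C=C(\OCOC)C1(CC=C(C)C)C(=O)C(C)=C1O[Si](C(C)C)(C(C)C)C(C)C | intermediate (not isolated)
22 | dienylketene O=C=C(CH3)–C(OSiiPr3)=C(prenyl)–C(OMOM)=CH–C(O)–CH2–CH(OSiEt3)Ar, R at the carbinol carbon, Z at the enol ether | COc1ccc(cc1CC=C(C)C)[C@H](O[Si](CC)(CC)CC)CC(=O)/C=C(\OCOC)C(CC=C(C)C)=C(O[Si](C(C)C)(C(C)C)C(C)C)C(C)=C=O | intermediate (not isolated)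
23 | (3R)-1-[2-hydroxy-6-(methoxymethoxy)-3-methyl-5-(3-methylbut-2-en-1-yl)-4-(triisopropylsilyloxy)phenyl]-3-[4-methoxy-3-(3-methylbut-2-en-1-yl)phenyl]-3-(triethylsilyloxy)propan-1-one | COc1ccc(cc1CC=C(C)C)[C@H](O[Si](CC)(CC)CC)CC(=O)c1c(O)c(C)c(O[Si](C(C)C)(C(C)C)C(C)C)c(CC=C(C)C)c1OCOC | intermediate (key-step product)
24 | (3R)-3-hydroxy-1-[2-hydroxy-6-(methoxymethoxy)-3-methyl-5-(3-methylbut-2-en-1-yl)-4-(triisopropylsilyloxy)phenyl]-3-[4-methoxy-3-(3-methylbut-2-en-1-yl)phenyl]propan-1-one | COc1ccc(cc1CC=C(C)C)[C@H](O)CC(=O)c1c(O)c(C)c(O[Si](C(C)C)(C(C)C)C(C)C)c(CC=C(C)C)c1OCOC | intermediate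
25 | (2S)-5-(methoxymethoxy)-2-[4-methoxy-3-(3-methylbut-2-en-1-yl)phenyl]-8-methyl-6-(3-methylbut-2-en-1-yl)-7-(triisopropylsilyloxy)-2,3-dihydro-4H-chromen-4-one | COc1ccc([C@@H]2CC(=O)c3c(OCOC)c(CC=C(C)C)c(O[Si](C(C)C)(C(C)C)C(C)C)c(C)c3O2)cc1CC=C(C)C | intermediate
26 | (2S)-7-hydroxy-5-(methoxymethoxy)-2-[4-methoxy-3-(3-methylbut-2-en-1-yl)phenyl]-8-methyl-6-(3-methylbut-2-en-1-yl)-2,3-dihydro-4H-chromen-4-one | COc1ccc([C@@H]2CC(=O)c3c(OCOC)c(CC=C(C)C)c(O)c(C)c3O2)cc1CC=C(C)C | intermediate (not isolated)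
27 | (2S)-5,7-dihydroxy-2-[4-methoxy-3-(3-methylbut-2-en-1-yl)phenyl]-8-methyl-6-(3-methylbut-2-en-1-yl)-2,3-dihydro-4H-chromen-4-one | COc1ccc([C@@H]2CC(=O)c3c(O)c(CC=C(C)C)c(O)c(C)c3O2)cc1CC=C(C)C | target

Total step count: 12. Longest linear sequence: 11 steps (steps 1 to 7 and 9 to 12, from 1 to 27); step 8 is a one-step branch.

Steps most likely to fail

Step 9. The excited diazo ketone may react as an acyl carbene and undergo a 1,2-hydrogen shift from the allylic CH2 on C6, giving a dienone before the alkenyl group can migrate. Light-induced E/Z isomerisation of the enol ether would in addition divert the ketene into a 2-pyranone. The fallback sets out from amide 9 and returns at phenol 26. It runs the same benzannulation on a diazo ketone whose diazo carbon carries no substituent, the classical substrate type, and adds the C6 prenyl group afterwards by aromatic Claisen rearrangement. MeMgBr should convert 9 into the methyl triketone enol F1, NaH/MeOCH2Cl into the Z enol ether F2, and LiN(SiMe3)2/CF3CO2CH2CF3 followed by MsN3/Et3N into the terminal diazo ketone F3. Irradiation with 19 and heating should give the C6-unsubstituted phenol F4. HF·pyridine would then give the alcohol F5, Mitsunobu closure the flavanone F6, and Bu4NF/AcOH the C7 phenol F7. Pd(PPh3)4-catalysed O-alkylation with tert-butyl 2-methylbut-3-en-2-yl carbonate should give the 1,1-dimethylallyl ether F8. Heating (PhNEt2, 130 °C) should move the allyl unit to C6 with allylic transposition, C8 being blocked by its methyl group, which gives 26.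

Step 6. Alkylation may take place in part on the C4 oxygen, or the enolate may react from an open conformation and give the E enol ether. The fallback sets out from ketone 6 and returns at 13. It forms the enol ether on an acylpyruvate ester, where the carbonyl next to the ester is the enolised one, and makes the homoprenyl ketone afterwards by a coupling that leaves ketones alone. The lithium enolate of 6 is condensed with diallyl oxalate (Claisen condensation) to the allyl 2,4-dioxo ester F9. NaH/MeOCH2Cl should give the enol ether F10, and Pd(PPh3)4/morpholine removes the allyl group to give the acid F11. EtSH, EDC and DMAP give the S-ethyl thioester F12. Fukuyama coupling with (4-methylpent-3-en-1-yl)zinc bromide (from 10, Zn, LiCl) and PdCl2(PPh3)2 should then give 13. The regiochemical advantage of this detour is modest, since the same electronic argument applies to 12.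

Step 11. The oxyphosphonium ion at C2 is p-methoxybenzylic and β to a ketone, so ionisation with loss of enantiopurity, or E1cB elimination to the chalcone, may compete with the SN2 closure. The fallback sets out from 24 and returns at 25; it gives up the stereocentre and recovers it by kinetic resolution, at the cost of half the material. PPTS in warm toluene dehydrates 24 to the chalcone F13. NaOAc in refluxing EtOH closes it by oxa-Michael addition to the racemic flavanone F14. Asymmetric transfer hydrogenation with Cp*RhCl(TsDPEN) (the enantiomer that reduces the (R)-ketone faster) in HCO2H/Et3N should reduce the (R)-enantiomer to the cis-flavan-4-ol F15, which is separated from unreacted (S)-flavanone 25.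

Further compounds
F1 | step 9 | (3Z,7R)-3-hydroxy-7-[4-methoxy-3-(3-methylbut-2-en-1-yl)phenyl]-7-(triethylsilyloxy)hept-3-ene-2,5-dione | COc1ccc(cc1CC=C(C)C)[C@H](O[Si](CC)(CC)CC)CC(=O)/C=C(\O)C(C)=O
F2 | step 9 | (3Z,7R)-3-(methoxymethoxy)-7-[4-methoxy-3-(3-methylbut-2-en-1-yl)phenyl]-7-(triethylsilyloxy)hept-3-ene-2,5-dione | COc1ccc(cc1CC=C(C)C)[C@H](O[Si](CC)(CC)CC)CC(=O)/C=C(\OCOC)C(C)=O
F3 | step 9 | (3Z,7R)-1-diazo-3-(methoxymethoxy)-7-[4-methoxy-3-(3-methylbut-2-en-1-yl)phenyl]-7-(triethylsilyloxy)hept-3-ene-2,5-dione | COc1ccc(cc1CC=C(C)C)[C@H](O[Si](CC)(CC)CC)CC(=O)/C=C(\OCOC)C(=O)C=[N+]=[N-]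
F4 | step 9 | (3R)-1-[2-hydroxy-6-(methoxymethoxy)-3-methyl-4-(triisopropylsilyloxy)phenyl]-3-[4-methoxy-3-(3-methylbut-2-en-1-yl)phenyl]-3-(triethylsilyloxy)propan-1-one | COc1ccc(cc1CC=C(C)C)[C@H](O[Si](CC)(CC)CC)CC(=O)c1c(O)c(C)c(O[Si](C(C)C)(C(C)C)C(C)C)cc1OCOC
F5 | step 9 | (3R)-3-hydroxy-1-[2-hydroxy-6-(methoxymethoxy)-3-methyl-4-(triisopropylsilyloxy)phenyl]-3-[4-methoxy-3-(3-methylbut-2-en-1-yl)phenyl]propan-1-one | COc1ccc(cc1CC=C(C)C)[C@H](O)CC(=O)c1c(O)c(C)c(O[Si](C(C)C)(C(C)C)C(C)C)cc1OCOC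
F6 | step 9 | (2S)-5-(methoxymethoxy)-2-[4-methoxy-3-(3-methylbut-2-en-1-yl)phenyl]-8-methyl-7-(triisopropylsilyloxy)-2,3-dihydro-4H-chromen-4-one | COc1ccc([C@@H]2CC(=O)c3c(OCOC)cc(O[Si](C(C)C)(C(C)C)C(C)C)c(C)c3O2)cc1CC=C(C)C
F7 | step 9 | (2S)-7-hydroxy-5-(methoxymethoxy)-2-[4-methoxy-3-(3-methylbut-2-en-1-yl)phenyl]-8-methyl-2,3-dihydro-4H-chromen-4-one | COc1ccc([C@@H]2CC(=O)c3c(OCOC)cc(O)c(C)c3O2)cc1CC=C(C)C
F8 | step 9 | (2S)-5-(methoxymethoxy)-2-[4-methoxy-3-(3-methylbut-2-en-1-yl)phenyl]-8-methyl-7-[(2-methylbut-3-en-2-yl)oxy]-2,3-dihydro-4H-chromen-4-one | COc1ccc([C@@H]2CC(=O)c3c(OCOC)cc(OC(C)(C)C=C)c(C)c3O2)cc1CC=C(C)C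
F9 | step 6 | prop-2-en-1-yl (2Z,6R)-2-hydroxy-6-[4-methoxy-3-(3-methylbut-2-en-1-yl)phenyl]-4-oxo-6-(triethylsilyloxy)hex-2-enoate | COc1ccc(cc1CC=C(C)C)[C@H](O[Si](CC)(CC)CC)CC(=O)/C=C(\O)C(=O)OCC=C
F10 | step 6 | prop-2-en-1-yl (2Z,6R)-2-(methoxymethoxy)-6-[4-methoxy-3-(3-methylbut-2-en-1-yl)phenyl]-4-oxo-6-(triethylsilyloxy)hex-2-enoate | COc1ccc(cc1CC=C(C)C)[C@H](O[Si](CC)(CC)CC)CC(=O)/C=C(\OCOC)C(=O)OCC=C
F11 | step 6 | (2Z,6R)-2-(methoxymethoxy)-6-[4-methoxy-3-(3-methylbut-2-en-1-yl)phenyl]-4-oxo-6-(triethylsilyloxy)hex-2-enoic acid | COc1ccc(cc1CC=C(C)C)[C@H](O[Si](CC)(CC)CC)CC(=O)/C=C(\OCOC)C(=O)O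
F12 | step 6 | S-ethyl (2Z,6R)-2-(methoxymethoxy)-6-[4-methoxy-3-(3-methylbut-2-en-1-yl)phenyl]-4-oxo-6-(triethylsilyloxy)hex-2-enethioate | COc1ccc(cc1CC=C(C)C)[C@H](O[Si](CC)(CC)CC)CC(=O)/C=C(\OCOC)C(=O)SCC
F13 | step 11 | (2E)-1-[2-hydroxy-6-(methoxymethoxy)-3-methyl-5-(3-methylbut-2-en-1-yl)-4-(triisopropylsilyloxy)phenyl]-3-[4-methoxy-3-(3-methylbut-2-en-1-yl)phenyl]prop-2-en-1-one | COc1ccc(/C=C/C(=O)c2c(O)c(C)c(O[Si](C(C)C)(C(C)C)C(C)C)c(CC=C(C)C)c2OCOC)cc1CC=C(C)C
F14 | step 11 | racemic 5-(methoxymethoxy)-2-[4-methoxy-3-(3-methylbut-2-en-1-yl)phenyl]-8-methyl-6-(3-methylbut-2-en-1-yl)-7-(triisopropylsilyloxy)-2,3-dihydro-4H-chromen-4-one | COc1ccc(C2CC(=O)c3c(OCOC)c(CC=C(C)C)c(O[Si](C(C)C)(C(C)C)C(C)C)c(C)c3O2)cc1CC=C(C)C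
F15 | step 11 | (2R,4R)-5-(methoxymethoxy)-2-[4-methoxy-3-(3-methylbut-2-en-1-yl)phenyl]-8-methyl-6-(3-methylbut-2-en-1-yl)-7-(triisopropylsilyloxy)-3,4-dihydro-2H-chromen-4-ol | COc1ccc([C@H]2C[C@@H](O)c3c(OCOC)c(CC=C(C)C)c(O[Si](C(C)C)(C(C)C)C(C)C)c(C)c3O2)cc1CC=C(C)C
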